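Atom labels used throughout: ring A is T1–T6 (T1 the spiro carbon, T2 the enone carbonyl, T3 the methyl-bearing alkene carbon, T4 the methoxy-bearing carbon, T5 the CMe2 carbon, T6 the saturated ketone). The cyclopentane is B1–B5 (B1 = T1, B2 = CH–isopropyl, B3 and B4 = CH2, B5 = pinane C2). The pinane keeps terpene numbering (pinane C1–C7, C6 the CMe2 bridge). Compound numbers 1–20 are those of the steps.

## The problem

Target 20 is a dispiro compound: ring A, a six-membered vinylogous methyl ester that also holds a saturated ketone, is spiro-joined at B1 to a cyclopentane, which is spiro-joined at B5 to C2 of a pinane. B1 and B5 are adjacent quaternary carbons and B2, next to B1, carries the isopropyl group, so three contiguous crowded centres sit on one five-membered ring; pinane C1 and C5 come with the terpene, whereas B5, B2 and B1 have to be made. B5 must hold the bulky B1 on the face of the gem-dimethyl bridge and the B4 methylene on the open face, the opposite of what an external reagent delivers to a trigonal pinane C2. B2 must place isopropyl cis to T2 and to pinane C3, and a ring fused across B1–B5 is the only nearby element that can bias it. B1 is stereogenic only because its two carbonyls differ (T2 beside C–Me, T6 beside CMe2), so its configuration is decided by which carbonyl is extended in which direction. The strained cyclobutane (no cation or radical at pinane C2, no strong acid), the acid-labile vinylogous ester and the non-enolisable 1,3-diketone T2–B1–T6 (retro-Claisen with alkoxides) limit the reagents. The enabling feature is pinane C3: it is a plain methylene in 20 and lies next to B5, so an oxygen parked there on the bridge face can carry a carbene onto the exocyclic C2=CH2 bond of a pinocarveol, whose methylene carbon is B4.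

## Retrosynthesis

**20 ⇒ 19 ⇒ 18 ⇒ 17.** The last operations remove what the tether leaves behind: the C–O bond at pinane C3, by radical deoxygenation through thiocarbonyl derivative 19, and the O–CH3 bond on T4. The oxygen cannot go earlier because until ring A is made it is the lactone oxygen. Methylation precedes deoxygenation because a free vinylogous acid would compete in the thioacylation. No skeletal simplification results; 17 already holds every carbon but the O-methyl. The forward steps must methylate the T4 oxygen and not the T2 oxygen, and must reduce the C3 radical before it fragments.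

**17 ⇒ 14 + 15.** Ring A is cut at T2–T3 and T5–T6, giving 2-methylpentan-3-one 15 and lactone ester 14. Cutting at B1 instead would postpone the quaternary centre to the end and lose the label on its carbonyls; cutting at T4 would need a one-carbon insert between two ketones. The cut removes a ring and six carbons and leaves B1 as a lactone carbonyl (T2) plus a methyl ester (T6). The forward reaction asks the ethyl-side enolate of 15 to take the lactone first, and the isopropyl methine of the resulting diketone 16 to close on the ester.

**14 ⇒ 13 ⇒ 12.** After isopropyl is returned to the isopropenyl group of 13, the B1–B2 bond is cut as a 5-exo radical closure of the B1 radical of 12 onto a trisubstituted alkene. A polar closure would require displacement at a secondary, branched B2. Forming B2–B3 or B3–B4 instead would not use the acidity of B1. The cyclopentane and the B2 stereocentre disappear. The forward step must be exo-selective and must put the side chain on the lactone-carbonyl face.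

**12 ⇒ 10 + 11; 10 ⇒ 8 + 9.** Cross-metathesis with 2-methylbut-2-ene 11 is undone to the terminal alkene 10. The B3–B4 bond is then cut while B1–B4 is reconnected, which turns the chain into the doubly activated cyclopropane 8 and allylmagnesium bromide 9. Allyl plus metathesis avoids the α/γ ambiguity of a prenyl nucleophile. Precursor 8 has only fourteen carbons. The forward opening must occur at B4 and not at a carbonyl.

**8 ⇒ 7.** The key cut removes B1–B5 and B1–B4 together, leaving the diazomalonate 7 of a pinocarveol. An untethered carbon nucleophile or radical adding to pinane C2 would arrive anti to the bridge and so put B1 on the wrong face; the alternatives below escape this only by delivering B4 instead. Tethering through the syn oxygen on pinane C3 enforces the hindered face. As a lactone the tether also labels one carbonyl of B1. Two rings, two bonds and two stereocentres reduce to one secondary carbinol. The forward step needs cyclopropanation to beat C–H insertion.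

**7 ⇒ 6 ⇒ 4 + 5; 4 ⇒ 3 ⇒ 1.** Diazo transfer and acylation with methyl malonyl chloride 5 lead back to cis-pinocarveol 4. Its hydroxyl is syn to the bridge because hydride attacks pinocarvone 3 from the open face. Enone 3 comes from (+)-α-pinene 1 by photooxygenation through hydroperoxide 2, which supplies pinane C1 and C5 and the exocyclic B4 in one operation.

## Roads not taken

Alternative 1: Ring A is cut at T2–T3 and B1–T6. Forward, the ethyl-ketone enolate of keto ester A3, methyl 2,2-dimethyl-3-oxopentanoate, is C-acylated by the spiro acid chloride A2. Excess LiN(iPr)2 then deprotonates the acylation product twice, and its B1 carbanion closes on the ester to give the enolised triketone A1.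
- Merits: ring A arrives nearly preformed, T5 is already quaternary in A3, the closure is one pot, and no oxygen has to be removed from pinane C3. In end-game step economy this road is better than the chosen one.
- Weak points: it is an end game only. Whatever builds A2 must still place the carboxyl-bearing carbon on the bridge face of B5. The B1 configuration is then set by the face on which a planar tertiary carbanion, flanked by quaternary B5, attacks a neopentyl ester, with the isopropyl group and the two pinane flanks pulling in different directions.
- Comparison: the chosen plan sets against the shorter end game a B1 that is fixed constitutionally by the lactone before ring A exists, and a B5 that is enforced by the tether. Both roads share the O-methylation regiochemistry question.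

Alternative 2: B4–B5 is cut together with a temporary B3–pinane C3 bond. Forward, the verbenone-type enone A5, which carries a malonate/enol acetate tether on pinane C2, undergoes sensitised crossed [2+2] photocycloaddition to the bicyclo[2.1.1]hexane A4. Acetate removal and retro-aldol cleavage then open the B3–C3 bond.
- Merits: 1,5-closure is the normal mode for a two-atom tether, and B4 adds to pinane C2 from the open face, so the innate facial bias is used and not opposed. In that respect it is better than the chosen plan.
- Weak points: the bicyclic enone chromophore of A5 is prone to photochemical 1,3-acyl shift. B2 must be set beforehand on the acyclic tether of A5. Two ketones (B3 and pinane C4) must later be deoxygenated. The two esters on B1 are only diastereotopic, so T2 and T6 have no label.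
- Comparison: the chosen plan replaces the photochemical step by a thermal catalytic one and supplies the carbonyl label that this road lacks, at the price of removing one oxygen.

Alternative 3: B4–B5 and B1–B2 are cut. Forward, a 4-methylpent-3-enyl radical from the redox-active ester A8 adds to B5 of the nopinone alkylidene malonate A7 from the open face. The malonyl radical closes 5-exo, and the oxidised tertiary radical is trapped by the cis ester to give lactone ester A6.
- Merits: it is convergent, forms both quaternary centres and the cyclopentane in one step, uses the innate facial bias, and its lactone also marks the carbonyl cis to the side chain. It is shorter than the chosen plan.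
- Weak points: a primary radical must add to the fully substituted carbon of the tetrasubstituted acceptor A7. The B2/B5 relationship is set by an acyclic malonyl radical with only the two pinane flanks to distinguish. Three events must succeed in sequence in one flask. A tertiary C–O bond must later be reduced.
- Comparison: the chosen plan is longer. It sets against this a B1–B5 bond made by an enforced, well-precedented intramolecular step, a B1–B2 closure on a rigid lactone-fused radical, and bonds formed one at a time so each can be checked.

Key step: step 5

Remark on the chemistry: 10 and 12 are expected as epimer mixtures at B1, and 16 at T3; these centres are drawn without configuration and become planar later. 17 is drawn as the enol on T4.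

## Route

Step 1
Reactants: 1 (1R,5R)-(+)-α-pinene
Product: 3 pinocarvone, via trans-pinocarveyl hydroperoxide 2 (not isolated)
Conditions: O2, tetraphenylporphyrin (cat.), visible light, Ac2O, pyridine, DMAP (cat.), CH2Cl2, 20 °C
Reagents that add atoms: dioxygen, O=O
Why: Schenck ene reaction of singlet oxygen at pinane C3 shifts the double bond to the exocyclic position; in situ acetylation and Kornblum–DeLaMare-type loss of acetic acid give the enone, so the C3 configuration of 2 is immaterial.

Step 2
Reactants: 3 pinocarvone
Product: 4 cis-pinocarveol
Conditions: NaBH4, CeCl3·7H2O, MeOH, −78 to 0 °C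
Reagents that add atoms: none
Why: Luche reduction gives 1,2-addition to the exocyclic enone; hydride enters from the face away from the gem-dimethyl bridge, so the hydroxyl ends syn to the bridge (3S).

Step 3
Reactants: 4 cis-pinocarveol; 5 methyl 3-chloro-3-oxopropanoate
Product: 6 cis-pinocarveyl methyl malonate
Conditions: pyridine, DMAP (cat.), CH2Cl2, 0 °C
Reagents that add atoms: none
Why: O-acylation of a secondary alcohol by an acid chloride under nucleophilic catalysis; the carbinol centre is untouched.

Step 4
Reactants: 6 cis-pinocarveyl methyl malonate
Product: 7 cis-pinocarveyl methyl diazomalonate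
Conditions: 4-acetamidobenzenesulfonyl azide, Et3N, MeCN, 0 to 20 °C
Reagents that add atoms: 4-acetamidobenzenesulfonyl azide, CC(=O)Nc1ccc(cc1)S(=O)(=O)N=[N+]=[N-]
Why: Regitz diazo transfer to an active methylene; a malonate is acidic enough for triethylamine.

Step 5
Reactants: 7 cis-pinocarveyl methyl diazomalonate
Product: 8 cyclopropane-fused γ-lactone methyl ester
Conditions: Rh2(OAc)4 (2 mol %), ClCH2CH2Cl, 80 °C, slow addition of 7 at high dilution
Reagents that add atoms: none
Why: Rh2(OAc)4 expels N2 from 7 to give an electrophilic rhodium carbenoid with two acceptor groups, which adds to the electron-rich 1,1-disubstituted C2=CH2 bond in a concerted, asynchronous [2+1] event with bonding to the terminal carbon B4 leading. The closest known reaction type is the intramolecular cyclopropanation of allylic diazomalonates to 1-alkoxycarbonyl-3-oxabicyclo[3.1.0]hexan-2-ones. The cyclopropane (B1–B4–B5) closes by the cycloaddition itself; the γ-lactone (B1, lactone carbonyl, O, pinane C3, B5) is completed in the same event through the ester tether, the new B1–B5 bond lying in the five-membered ring. B5 is controlled by the ester oxygen on pinane C3: it is syn to the gem-dimethyl bridge and a five-membered lactone can only be cis-fused, so B1 bonds on that face and B4 is left anti. B1 follows from the cis fusion of the two small rings and now carries one lactone carbonyl (future T2, cis to pinane C3) and one free ester (future T6). The step needs chemoselectivity for the alkene over 1,5-insertion into the C4–H bond and over carbene dimerisation; the nucleophilic alkene, the acceptor/acceptor carbenoid and slow addition should secure it.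

Step 6
Reactants: 8 cyclopropane-fused γ-lactone methyl ester; 9 allylmagnesium bromide
Product: 10 but-3-enyl γ-lactone methyl ester
Conditions: CuBr·SMe2 (20 mol %), THF, −78 to −30 °C, slow addition of 9; aq NH4Cl
Reagents that add atoms: none
Why: Copper-catalysed homoconjugate (SN2-type) addition of allylmagnesium bromide to a doubly activated cyclopropane at the unsubstituted carbon B4, cleaving B1–B4; the enolate released shields both carbonyls from further attack, and B5 is not touched.

Step 7
Reactants: 10 but-3-enyl γ-lactone methyl ester; 11 2-methylbut-2-ene
Product: 12 (4-methylpent-3-enyl) γ-lactone methyl ester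
Conditions: second-generation Grubbs catalyst (5 mol %), 11/CH2Cl2, 40 °C
Reagents that add atoms: none
Why: Olefin cross-metathesis of a terminal alkene with excess 2-methylbut-2-ene, the standard way to turn an allyl into a prenyl-type terminus.

Step 8
Reactants: 12 (4-methylpent-3-enyl) γ-lactone methyl ester
Product: 13 isopropenyl spiro-cyclopentane lactone ester
Conditions: Mn(OAc)3·2H2O (2.2 equiv), Cu(OAc)2·H2O (cat.), AcOH, 70 °C
Reagents that add atoms: none
Why: Oxidative free-radical cyclisation: the trivalent manganese enolate gives the electrophilic B1 radical, which closes 5-exo-trig on B2; the tertiary radical is oxidised by divalent copper to the isopropenyl group. Ring fusion to the lactone is necessarily cis, and a chair-like transition state with the pinane bridgehead branch of B5 pseudo-equatorial puts the side chain on the lactone-carbonyl face, trans to the ester.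

Step 9
Reactants: 13 isopropenyl spiro-cyclopentane lactone ester
Product: 14 isopropyl spiro-cyclopentane lactone ester
Conditions: H2 (1 atm), Pd/C, EtOAc, 20 °C
Reagents that add atoms: none
Why: Catalytic hydrogenation of the only alkene; no stereocentre is formed and the cyclobutane is inert at this pressure.

Step 10
Reactants: 14 isopropyl spiro-cyclopentane lactone ester; 15 2-methylpentan-3-one
Product: 17 pinane-C3-hydroxy triketone (enol form), via ring-opened hydroxy diketone ester 16 (not isolated)
Conditions: 15, LiN(iPr)2 (excess), THF, −78 °C; then 14, −78 to 20 °C; aq NH4Cl, 0 °C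
Reagents that add atoms: none
Why: Crossed Claisen condensation followed by Dieckmann-type acylation of a β-diketone dianion: the kinetic ethyl-side enolate (T3) opens the strained cis-fused lactone at T2 rather than the buried ester; the excess amide then removes the isopropyl methine proton of 16 and T5 closes 6-exo-trig on the ester. The lactone-first order is what fixes B1, and 14 has no enolisable proton.

Step 11
Reactants: 17 pinane-C3-hydroxy triketone (enol form)
Product: 18 pinane-C3-hydroxy methyl enol ether
Conditions: Me3SiCHN2, toluene/MeOH, 0 °C
Reagents that add atoms: (trimethylsilyl)diazomethane, C[Si](C)(C)C=[N+]=[N-]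
Why: Diazoalkane O-methylation of a vinylogous acid, selective for the acidic enol over the secondary alcohol; the T4 oxygen beside CMe2 is less shielded than the T2 oxygen, which is flanked by the spiro centre and the isopropyl group and can accept a hydrogen bond from the C3 hydroxyl.

Step 12
Reactants: 18 pinane-C3-hydroxy methyl enol ether
Product: 19 O-(imidazol-1-ylthiocarbonyl) derivative of 18
Conditions: 1,1'-thiocarbonyldiimidazole, DMAP (cat.), ClCH2CH2Cl, 80 °C
Reagents that add atoms: 1,1'-thiocarbonyldiimidazole, S=C(n1ccnc1)n1ccnc1
Why: Neutral thioacylation of a hindered secondary alcohol (first half of the Barton–McCombie deoxygenation); no alkoxide is generated, which protects the 1,3-diketone from retro-Claisen cleavage.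

Step 13
Reactants: 19 O-(imidazol-1-ylthiocarbonyl) derivative of 18
Product: 20 target, CNP0307059.1
Conditions: Bu3SnH (excess, ≥0.2 M), AIBN (cat.), toluene, 100 °C
Reagents that add atoms: none
Why: Barton–McCombie radical deoxygenation; the secondary radical at pinane C3 is not cyclobutylcarbinyl, so the cyclobutane stays closed, and the high stannane concentration lets hydrogen transfer outrun β-scission of the B5–B1 bond.

## Compound list

1 | (1R,5R)-(+)-α-pinene | CC1=CC[C@@H]2C[C@H]1C2(C)C | starting material
2 | trans-pinocarveyl hydroperoxide, (1S,3R,5S)-3-hydroperoxy-6,6-dimethyl-2-methylidenebicyclo[3.1.1]heptane, OOH anti to the bridge | C=C1[C@H](OO)C[C@@H]2C[C@H]1C2(C)C | intermediate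
3 | pinocarvone, (1S,5S)-6,6-dimethyl-2-methylidenebicyclo[3.1.1]heptan-3-one | C=C1C(=O)C[C@@H]2C[C@H]1C2(C)C | intermediate
4 | cis-pinocarveol, (1S,3S,5S)-6,6-dimethyl-2-methylidenebicyclo[3.1.1]heptan-3-ol, OH syn to the gem-dimethyl bridge | C=C1[C@@H](O)C[C@@H]2C[C@H]1C2(C)C | intermediate
5 | methyl 3-chloro-3-oxopropanoate | COC(=O)CC(=O)Cl | starting material
6 | cis-pinocarveyl methyl malonate (ester oxygen syn to the bridge) | C=C1[C@@H](OC(=O)CC(=O)OC)C[C@@H]2C[C@H]1C2(C)C | intermediate
7 | cis-pinocarveyl methyl diazomalonate | C=C1[C@@H](OC(=O)C(=[N+]=[N-])C(=O)OC)C[C@@H]2C[C@H]1C2(C)C | intermediate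
8 | cyclopropane-fused γ-lactone methyl ester: cyclopropane spiro at pinane C2, lactone cis-fused from B1 to the oxygen on pinane C3; B1 and that oxygen syn to the bridge, B4 anti | COC(=O)[C@]12C[C@@]13[C@@H](OC2=O)C[C@@H]4C[C@H]3C4(C)C | intermediate
9 | allylmagnesium bromide | C=CC[Mg]Br | starting material
10 | γ-lactone methyl ester with a but-3-enyl chain on B5 (anti to the bridge); B1 is CH, epimer mixture | C=CCC[C@]12C(C(=O)OC)C(=O)O[C@H]1C[C@@H]3C[C@H]2C3(C)C | intermediate
11 | 2-methylbut-2-ene | CC=C(C)C | starting material
12 | γ-lactone methyl ester with a 4-methylpent-3-enyl chain on B5; B1 epimer mixture | CC(C)=CCC[C@]12C(C(=O)OC)C(=O)O[C@H]1C[C@@H]3C[C@H]2C3(C)C | intermediate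
13 | spiro-cyclopentane lactone ester, isopropenyl on B2 cis to the lactone carbonyl, ester on B1 trans to it | COC(=O)[C@]12[C@@H](C(C)=C)CC[C@@]13[C@@H](OC2=O)C[C@@H]4C[C@H]3C4(C)C | intermediate
14 | spiro-cyclopentane lactone ester, isopropyl on B2 cis to the lactone carbonyl | COC(=O)[C@]12[C@@H](C(C)C)CC[C@@]13[C@@H](OC2=O)C[C@@H]4C[C@H]3C4(C)C | intermediate
15 | 2-methylpentan-3-one | CCC(=O)C(C)C | starting material
16 | ring-opened hydroxy β-diketone methyl ester (2,4-dimethyl-3-oxopentanoyl group on B1 cis to the C3 hydroxyl) | COC(=O)[C@]1(C(=O)C(C)C(=O)C(C)C)[C@@H](C(C)C)CC[C@@]12[C@@H](O)C[C@@H]3C[C@H]2C3(C)C | intermediate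
17 | O-demethyl target bearing a hydroxyl on pinane C3 (syn to the bridge), enol on T4 | OC1=C(C)C(=O)[C@@]2(C(=O)C1(C)C)[C@@H](C(C)C)CC[C@@]21[C@@H](O)C[C@@H]2C[C@H]1C2(C)C | intermediate
18 | target bearing a hydroxyl on pinane C3 (syn to the bridge) | COC1=C(C)C(=O)[C@@]2(C(=O)C1(C)C)[C@@H](C(C)C)CC[C@@]21[C@@H](O)C[C@@H]2C[C@H]1C2(C)C | intermediate
19 | O-(imidazol-1-ylthiocarbonyl) derivative of 18 | COC1=C(C)C(=O)[C@@]2(C(=O)C1(C)C)[C@@H](C(C)C)CC[C@@]21[C@@H](OC(=S)n3ccnc3)C[C@@H]2C[C@H]1C2(C)C | intermediate
20 | CNP0307059.1 | COC1=C(C)C(=O)[C@@]2(C(=O)C1(C)C)[C@@H](C(C)C)CC[C@@]21CC[C@@H]2C[C@H]1C2(C)C | target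

## Step count and risks

Total: 13 steps. Longest linear sequence: 13 steps from 1; fragments 5, 9, 11 and 15 are bought.

**Step 5 (key step).** The carbenoid must reach the alkene from the face lying under the syn methyl of the bridge. If that approach is too slow, insertion into the C4–H bond on the same face or carbene dimerisation would take over. Cu(MeCN)4PF6, a monovalent copper salt that inserts into C–H bonds less readily, is the first adjustment. The fallback changes the mechanism and sets out from 6: iodocarbocyclisation (I2, Ti(OtBu)4, CuO, CH2Cl2) lets the malonate carbon attack the iodonium-activated alkene at the tertiary carbon, syn to its own tether, giving the iodomethyl lactone F1. DBU then closes B1–B4 by 3-exo-tet displacement, and the route is rejoined at 8.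

**Step 10.** Two things can fail. The enolate may attack the ester before the lactone, which would invert the sense of B1. The more likely failure is that the hindered methine dianion does not form or does not close on the neopentyl ester, stalling at 16. The fallback sets out from 14 and reverses the roles. The methyl ester is cleaved at the methyl carbon (n-PrSLi, HMPA, 25 °C) to the lactone acid F4, which is converted with oxalyl chloride into the acid chloride F5. Lewis-acid-mediated C-acylation (ZnCl2 or TiCl4, CH2Cl2) of the tetrasubstituted trimethylsilyl enol ether F6 (made from 15 with Me3SiCl, NaI, Et3N) gives the lactone diketone F7. LiN(SiMe3)2 then closes the unhindered ethyl-ketone enolate on the lactone carbonyl, and the route is rejoined at 17.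

**Step 8.** Enolisation of the crowded B1–H by trivalent manganese may be slow, and facial selectivity at B2 may be poor, since the preference rests on a transition-state argument only. The fallback sets out from 12: bromination (NaH, N-bromosuccinimide, THF) gives the bromomalonate F3. Reductive radical cyclisation (Bu3SnH, Et3B/air, low temperature) generates the same radical without enolisation, at a temperature that favours the chair pathway, and ends by hydrogen transfer. It rejoins the route at 14.

**Step 6.** Direct 1,2-addition of allylmagnesium bromide to the lactone or ester may compete with homoconjugate opening. The fallback sets out from 8: opening with PhSeNa (from PhSeSePh and NaBH4) gives the selenide F2. Keck radical allylation (allyltributylstannane, AIBN, benzene, 80 °C) of the primary B4 radical then rejoins the route at 10.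

**Step 11.** The ambident enolate may be alkylated at the T2 oxygen, or the C3 hydroxyl may close onto T2 if acid is present. The fallback sets out from 17 and replaces kinetic alkylation by equilibrium control after the hydroxyl is gone. Thioacylation with 1,1'-thiocarbonyldiimidazole (aqueous work-up frees the enol) gives the imidazolide F8. Bu3SnH/AIBN gives the deoxygenated triketone F9. Acid-catalysed etherification (HC(OMe)3, MeOH, TsOH cat.) should then settle on the less congested T4 ether and rejoins the route at 20.

**Step 13.** β-Scission of the B5–B1 bond of the C3 radical would give a dicarbonyl-stabilised radical that can re-close, scrambling B5. The fallback sets out from 18 and avoids a radical at C3: syn-elimination with the Burgess reagent (benzene, 60 °C) gives the C3=C4 alkene F10, and hydrogenation (H2, Pd/C) rejoins the route at 20.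

## Further compounds

F1 | step 5 | iodomethyl γ-lactone methyl ester (CH2I on B5 anti to the bridge) | IC[C@]12C(C(=O)OC)C(=O)O[C@H]1C[C@@H]3C[C@H]2C3(C)C
F2 | step 6 | (phenylselanyl)methyl γ-lactone methyl ester | c1ccccc1[Se]C[C@]12C(C(=O)OC)C(=O)O[C@H]1C[C@@H]3C[C@H]2C3(C)C
F3 | step 8 | B1-bromo derivative of 12 | CC(C)=CCC[C@]12C(Br)(C(=O)OC)C(=O)O[C@H]1C[C@@H]3C[C@H]2C3(C)C
F4 | step 10 | lactone carboxylic acid from 14 | OC(=O)[C@]12[C@@H](C(C)C)CC[C@@]13[C@@H](OC2=O)C[C@@H]4C[C@H]3C4(C)C
F5 | step 10 | lactone acid chloride | ClC(=O)[C@]12[C@@H](C(C)C)CC[C@@]13[C@@H](OC2=O)C[C@@H]4C[C@H]3C4(C)C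
F6 | step 10 | trimethyl[(2-methylpent-2-en-3-yl)oxy]silane | CCC(O[Si](C)(C)C)=C(C)C
F7 | step 10 | lactone bearing a 2,2-dimethyl-3-oxopentanoyl group on B1 | CCC(=O)C(C)(C)C(=O)[C@]12[C@@H](C(C)C)CC[C@@]13[C@@H](OC2=O)C[C@@H]4C[C@H]3C4(C)C
F8 | step 11 | O-(imidazol-1-ylthiocarbonyl) derivative of 17 at pinane C3 | OC1=C(C)C(=O)[C@@]2(C(=O)C1(C)C)[C@@H](C(C)C)CC[C@@]21[C@@H](OC(=S)n3ccnc3)C[C@@H]2C[C@H]1C2(C)C
F9 | step 11 | deoxygenated enolised triketone (O-demethyl target, identical with A1) | OC1=C(C)C(=O)[C@@]2(C(=O)C1(C)C)[C@@H](C(C)C)CC[C@@]21CC[C@@H]2C[C@H]1C2(C)C
F10 | step 13 | C3=C4 alkene of the target skeleton | COC1=C(C)C(=O)[C@@]2(C(=O)C1(C)C)[C@@H](C(C)C)CC[C@@]21C=C[C@@H]2C[C@H]1C2(C)C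
A1 | alternative 1 | enolised spiro triketone (O-demethyl target) | OC1=C(C)C(=O)[C@@]2(C(=O)C1(C)C)[C@@H](C(C)C)CC[C@@]21CC[C@@H]2C[C@H]1C2(C)C
A2 | alternative 1 | spiro acid chloride (B1 epimerisable) | ClC(=O)C1[C@@H](C(C)C)CC[C@@]12CC[C@@H]3C[C@H]2C3(C)C
A3 | alternative 1 | methyl 2,2-dimethyl-3-oxopentanoate | CCC(=O)C(C)(C)C(=O)OC
A4 | alternative 2 | crossed photoadduct (β-acetoxy ketone) | COC(=O)C1(C(=O)OC)[C@@H](C(C)C)[C@]2(OC(C)=O)C[C@@]13[C@H]2C(=O)[C@@H]4C[C@H]3C4(C)C
A5 | alternative 2 | enone with malonate/enol acetate tether on pinane C2 | COC(=O)C(C(=O)OC)([C@@H](C(C)C)C(OC(C)=O)=C)C1=CC(=O)[C@@H]2C[C@H]1C2(C)C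
A6 | alternative 3 | cis-fused lactone ester of the spiro cyclopentane | O=C1OC(C)(C)[C@H]2CC[C@@]3(CC[C@@H]4C[C@H]3C4(C)C)[C@@]12C(=O)OC
A7 | alternative 3 | nopinone alkylidene malonate | COC(=O)C(C(=O)OC)=C1CC[C@@H]2C[C@H]1C2(C)C
A8 | alternative 3 | N-(5-methylhex-4-enoyloxy)phthalimide | CC(C)=CCCC(=O)ON1C(=O)c2ccccc2C1=O
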